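## Retrosynthetic overview

1. The target comes from oxidation and ketal hydrolysis of a bicyclic β-hydroxy ketone, which is made by intramolecular aldol addition (C3 onto the C4 aldehyde) of a ring B keto aldehyde; ring A is closed last.
2. The keto aldehyde comes from C5 formylation/methylation and C1 prenylation of a ring B 2-acylcyclohexanone; both quaternary carbons are set by alkylation trans to the C7 side chain.
3. The 2-acylcyclohexanone comes from a conjugate methyl addition/C-acylation that joins fragment 1, (S)-4-prenylcyclohex-2-enone, to fragment 2, a ketal-protected 4-methyl-3-oxopentanoyl benzotriazole.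
4. Fragment 1 comes from an organocatalytic Michael addition of 5-methylhex-4-enal to methyl vinyl ketone and an intramolecular aldol condensation (ring B is formed first); fragment 2 comes from methyl 4-methyl-3-oxopentanoate.
5. Ring order: ring B (aldol condensation), then ring A (aldol addition), giving the bicyclo[3.3.1]nonane.

Assumption: the target is handled as the enol tautomer drawn in the given SMILES, and the labels C1–C9 of its bicyclic core (C9 bridging ketone, C1 prenyl-bearing and C5 methyl-bearing bridgeheads, C8 = CMe2, C7 = CH–prenyl) are used for the corresponding atoms of all intermediates.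

## Route

Step 1
Reactants: 1 2-methylbut-3-en-2-ol; 2 ethyl vinyl ether
Product: 4 5-methylhex-4-enal, via allyl vinyl ether 3 (not isolated)
Conditions: 2 (5 equiv), H3PO4 (cat.), sealed tube, 120 °C
Reagents that add atoms: none
Why: Acid-catalysed transetherification gives the tertiary allyl vinyl ether, whose [3,3]-sigmatropic Claisen rearrangement delivers the γ,δ-unsaturated aldehyde carrying the prenyl-type olefin; no stereocentre is formed.

Step 2
Reactants: 4 5-methylhex-4-enal; 5 methyl vinyl ketone
Product: 6 (S)-2-(3-methylbut-2-en-1-yl)-5-oxohexanal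
Conditions: (S)-2-[methoxy(diphenyl)methyl]pyrrolidine (5 mol %), ethyl 3,4-dihydroxybenzoate (20 mol %), neat, 4 °C
Reagents that add atoms: none
Why: Enamine-catalysed asymmetric Michael addition in which the E-enamine of 4 is shielded on its Re face by the methoxy(diphenyl)methyl group of the (S)-catalyst and attacks the enone through its Si face, which sets the future C7 centre as S.

Step 3
Reactants: 6 (S)-2-(3-methylbut-2-en-1-yl)-5-oxohexanal
Product: 8 (S)-4-(3-methylbut-2-en-1-yl)cyclohex-2-en-1-one, via aldol adduct 7 (not isolated)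
Conditions: LiOH (0.2 equiv), i-PrOH, 23 °C
Reagents that add atoms: none
Why: Intramolecular aldol condensation (the methyl ketone enolate adds to the aldehyde in a six-membered ring and the β-hydroxy ketone dehydrates by E1cB) closes ring B, and the C7 centre is carried through because cyclisation outruns enolisation of the aldehyde.

Step 4
Reactants: 9 methyl 4-methyl-3-oxopentanoate
Product: 10 methyl 2-(2-isopropyl-1,3-dioxolan-2-yl)acetate
Conditions: ethylene glycol (3 equiv), TsOH (cat.), toluene, Dean–Stark, reflux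
Reagents that add atoms: ethylene glycol, OCCO
Why: Acid-catalysed ketalisation with azeotropic removal of water masks the isobutyryl ketone, so that the neighbouring methylene stays only singly activated in the later enolate steps.

Step 5
Reactants: 10 methyl 2-(2-isopropyl-1,3-dioxolan-2-yl)acetate
Product: 11 2-(2-isopropyl-1,3-dioxolan-2-yl)acetic acid
Conditions: LiOH, THF–H2O, 23 °C; then 1 M HCl to pH 4, 0 °C
Reagents that add atoms: lithium hydroxide, [Li+].[OH-]
Why: Ester saponification, safe here because the β-carbonyl group is a base-stable ketal and the acid is liberated cold at pH 4.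

Step 6
Reactants: 12 1H-benzotriazole; 13 methanesulfonyl chloride
Product: 14 1-(methylsulfonyl)-1H-benzotriazole
Conditions: pyridine, toluene, 23 °C
Reagents that add atoms: none
Why: N-Sulfonylation of benzotriazole gives the crystalline activating reagent needed for the next step.

Step 7
Reactants: 11 2-(2-isopropyl-1,3-dioxolan-2-yl)acetic acid; 14 1-(methylsulfonyl)-1H-benzotriazole
Product: 15 1-[(2-isopropyl-1,3-dioxolan-2-yl)acetyl]-1H-benzotriazole
Conditions: Et3N, THF, reflux
Reagents that add atoms: none
Why: Base-mediated acyl activation (the carboxylate is activated by the sulfonyl benzotriazole and the released benzotriazolide takes up the acyl group) gives the N-acylbenzotriazole without any acid, so the ketal survives.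

Step 8
Reactants: 8 (S)-4-(3-methylbut-2-en-1-yl)cyclohex-2-en-1-one; 15 1-[(2-isopropyl-1,3-dioxolan-2-yl)acetyl]-1H-benzotriazole
Product: 17 (3S,4S)-2-[(2-isopropyl-1,3-dioxolan-2-yl)acetyl]-3-methyl-4-(3-methylbut-2-en-1-yl)cyclohexan-1-one as its enol, via bromomagnesium enolate 16 (not isolated)
Conditions: MeMgBr (1.2 equiv), CuBr·SMe2 (5 mol %), THF, −40 °C; then 15, −40 → 0 °C; aq NH4Cl
Reagents that add atoms: methylmagnesium bromide, C[Mg]Br
Why: Copper-catalysed conjugate addition places the methyl group trans to the C7 side chain (a transient C8 centre) and gives the regiodefined magnesium enolate, which is C-acylated by the N-acylbenzotriazole in a crossed Claisen condensation that unites the two fragments.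

Step 9
Reactants: 17 (3S,4S)-2-acyl-3-methyl-4-prenylcyclohexanone (enol)
Product: 20 (4S)-2-[(2-isopropyl-1,3-dioxolan-2-yl)acetyl]-3-methyl-4-(3-methylbut-2-en-1-yl)cyclohex-2-en-1-one, via selenide 18 (not isolated), via selenoxide 19 (not isolated)
Conditions: PhSeCl, pyridine, CH2Cl2, 0 °C; then mCPBA (1.0 equiv), −78 → 23 °C
Reagents that add atoms: none
Why: α-Selenenylation of the β-diketone enol at C1 followed by selenoxide syn-elimination toward C8–H, the only β-hydrogen, gives the 2-acyl enone and removes the transient C8 centre while C7 is not touched.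

Step 10
Reactants: 20 (4S)-2-acyl-3-methyl-4-prenylcyclohex-2-enone
Product: 22 (2R,4S)-2-[(2-isopropyl-1,3-dioxolan-2-yl)acetyl]-3,3-dimethyl-2,4-bis(3-methylbut-2-en-1-yl)cyclohexan-1-one, via lithium enolate 21 (not isolated)
Conditions: Me2CuLi (1.3 equiv), Et2O, −78 → −20 °C; then prenyl bromide (3 equiv), DMPU, −20 → 23 °C; aq NH4Cl
Reagents that add atoms: lithium dimethylcuprate, [Li+].C[Cu-]C; 1-bromo-3-methylbut-2-ene, CC(C)=CCBr
Why: Cuprate 1,4-addition to the doubly activated enone builds the gem-dimethyl carbon C8, and the β-diketone enolate is then C-alkylated (SN2) on the face anti to the pseudo-axial C8 methyl group, which puts the new prenyl group trans and the acyl group cis to the C7 side chain and so sets C1.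

Step 11
Reactants: 23 2,2,2-trifluoroethanol; 24 formic acid
Product: 25 2,2,2-trifluoroethyl formate
Conditions: neat, 80 °C; fractional distillation
Reagents that add atoms: none
Why: Fischer esterification with the product distilled out gives a reactive formate whose alkoxide leaving group is too weak a nucleophile to cleave β-dicarbonyl compounds.

Step 12
Reactants: 22 (2R,4S)-2-acyl-3,3-dimethyl-2,4-diprenylcyclohexanone; 25 2,2,2-trifluoroethyl formate
Product: 27 (2S,4R,6Z)-6-(hydroxymethylidene)-2-[(2-isopropyl-1,3-dioxolan-2-yl)acetyl]-3,3-dimethyl-2,4-bis(3-methylbut-2-en-1-yl)cyclohexan-1-one, via lithium enolate 26 (not isolated)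
Conditions: LiN(i-Pr)2 (1.1 equiv), THF, −78 °C; then 25, −78 → 0 °C; aq NH4Cl
Reagents that add atoms: none
Why: Kinetic deprotonation occurs at the accessible ring methylene C5 and not at the neopentyl-like side-chain methylene, and the enolate is C-formylated by the activated formate (crossed Claisen condensation) to the chelated Z-hydroxymethylene ketone, the configuration at C1 and C7 staying as in 22.

Step 13
Reactants: 27 (6Z)-6-(hydroxymethylidene) ketone
Product: 28 (1R,3S,5R)-3-[(2-isopropyl-1,3-dioxolan-2-yl)acetyl]-1,4,4-trimethyl-3,5-bis(3-methylbut-2-en-1-yl)-2-oxocyclohexane-1-carbaldehyde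
Conditions: MeI, K2CO3, acetone, 23 °C
Reagents that add atoms: iodomethane, CI
Why: C-Alkylation of the potassium salt of the β-keto aldehyde in which iodomethane enters axially on the ring face opposite to the C7 side chain, so that C5 is set with methyl trans and formyl cis to that side chain and hence cis to the C1 acyl group.

Step 14
Reactants: 28 ring B keto aldehyde
Product: 29 (1S,5R,7R)-4-hydroxy-3-(2-isopropyl-1,3-dioxolan-2-yl)-5,8,8-trimethyl-1,7-bis(3-methylbut-2-en-1-yl)bicyclo[3.3.1]nonane-2,9-dione (C3 and C4 epimers)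
Conditions: lithium 2,2,6,6-tetramethylpiperidide (1.1 equiv), THF, −78 °C; then AcOH, −78 °C
Reagents that add atoms: none
Why: Intramolecular aldol addition in which the only enolisable carbon, C3, attacks the C4 aldehyde through a six-membered transition state that requires the cis acyl and formyl groups, closing ring A of the bicyclo[3.3.1]nonane on the fixed C1, C5 and C7 centres (the new C3 and C4 centres are erased in step 15).

Step 15
Reactants: 29 bicyclic β-hydroxy ketone
Product: 31 (1R,5R,7R)-4-hydroxy-5,8,8-trimethyl-1,7-bis(3-methylbut-2-en-1-yl)-3-(2-methylpropanoyl)bicyclo[3.3.1]non-3-ene-2,9-dione (CNP0265287.1), via trione ketal 30 (not isolated)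
Conditions: Dess–Martin periodinane, CH2Cl2, 23 °C; then 1 M HCl, THF, 23 °C
Reagents that add atoms: water, O
Why: Dess–Martin oxidation of the secondary alcohol gives the 2-substituted 1,3-diketone and acid-catalysed hydrolysis of the dioxolane then frees the isobutyryl ketone, the product settling as the hydrogen-bonded enolised β-triketone with C1, C5 and C7 unchanged.

## Compound list

1 | 2-methylbut-3-en-2-ol | CC(C)(O)C=C | starting material
2 | ethyl vinyl ether (ethoxyethene) | C=COCC | starting material
3 | 3-methyl-3-(vinyloxy)but-1-ene | C=COC(C)(C)C=C | intermediate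
4 | 5-methylhex-4-enal | CC(C)=CCCC=O | intermediate
5 | methyl vinyl ketone (but-3-en-2-one) | CC(=O)C=C | starting material
6 | (S)-2-(3-methylbut-2-en-1-yl)-5-oxohexanal | CC(C)=CC[C@@H](C=O)CCC(C)=O | intermediate
7 | (4S)-3-hydroxy-4-(3-methylbut-2-en-1-yl)cyclohexan-1-one, both C3 epimers | CC(C)=CC[C@@H]1CCC(=O)CC1O | intermediate
8 | (S)-4-(3-methylbut-2-en-1-yl)cyclohex-2-en-1-one | CC(C)=CC[C@@H]1CCC(=O)C=C1 | intermediate
9 | methyl 4-methyl-3-oxopentanoate | COC(=O)CC(=O)C(C)C | starting material
10 | methyl 2-(2-isopropyl-1,3-dioxolan-2-yl)acetate | COC(=O)CC1(C(C)C)OCCO1 | intermediate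
11 | 2-(2-isopropyl-1,3-dioxolan-2-yl)acetic acid | OC(=O)CC1(C(C)C)OCCO1 | intermediate
12 | 1H-benzotriazole | c1ccc2[nH]nnc2c1 | starting material
13 | methanesulfonyl chloride | CS(=O)(=O)Cl | starting material
14 | 1-(methylsulfonyl)-1H-benzotriazole | CS(=O)(=O)n1nnc2ccccc12 | intermediate
15 | 1-[(2-isopropyl-1,3-dioxolan-2-yl)acetyl]-1H-benzotriazole | O=C(CC1(C(C)C)OCCO1)n1nnc2ccccc12 | intermediate
16 | bromomagnesium enolate (toward C1) of (4S)-3-methyl-4-(3-methylbut-2-en-1-yl)cyclohexanone, methyl and side chain trans | CC(C)=CC[C@@H]1CCC(O[Mg]Br)=C[C@H]1C | intermediate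
17 | (3S,4S)-2-[(2-isopropyl-1,3-dioxolan-2-yl)acetyl]-3-methyl-4-(3-methylbut-2-en-1-yl)cyclohexan-1-one, drawn as its ring enol, 3,4-trans | CC(C)=CC[C@@H]1CCC(O)=C(C(=O)CC2(C(C)C)OCCO2)[C@H]1C | intermediate
18 | (3S,4S)-2-[(2-isopropyl-1,3-dioxolan-2-yl)acetyl]-3-methyl-4-(3-methylbut-2-en-1-yl)-2-(phenylselanyl)cyclohexan-1-one | CC(C)=CC[C@@H]1CCC(=O)C([Se]c2ccccc2)(C(=O)CC3(C(C)C)OCCO3)[C@H]1C | intermediate
19 | selenoxide of 18, 2-(phenylseleninyl) compound | CC(C)=CC[C@@H]1CCC(=O)C([Se](=O)c2ccccc2)(C(=O)CC3(C(C)C)OCCO3)[C@H]1C | intermediate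
20 | (4S)-2-[(2-isopropyl-1,3-dioxolan-2-yl)acetyl]-3-methyl-4-(3-methylbut-2-en-1-yl)cyclohex-2-en-1-one | CC(C)=CC[C@@H]1CCC(=O)C(C(=O)CC2(C(C)C)OCCO2)=C1C | intermediate
21 | lithium enolate of (4S)-2-[(2-isopropyl-1,3-dioxolan-2-yl)acetyl]-3,3-dimethyl-4-(3-methylbut-2-en-1-yl)cyclohexan-1-one | CC(C)=CC[C@@H]1CCC(O[Li])=C(C(=O)CC2(C(C)C)OCCO2)C1(C)C | intermediate
22 | (2R,4S)-2-[(2-isopropyl-1,3-dioxolan-2-yl)acetyl]-3,3-dimethyl-2,4-bis(3-methylbut-2-en-1-yl)cyclohexan-1-one, the two prenyl groups trans | CC(C)=CC[C@@H]1CCC(=O)[C@](CC=C(C)C)(C(=O)CC2(C(C)C)OCCO2)C1(C)C | intermediate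
23 | 2,2,2-trifluoroethanol | OCC(F)(F)F | starting material
24 | formic acid | OC=O | starting material
25 | 2,2,2-trifluoroethyl formate | O=COCC(F)(F)F | intermediate
26 | lithium enolate of 22 toward the ring methylene C5 | CC(C)=CC[C@@H]1CC=C(O[Li])[C@](CC=C(C)C)(C(=O)CC2(C(C)C)OCCO2)C1(C)C | intermediate
27 | (2S,4R,6Z)-6-(hydroxymethylidene)-2-[(2-isopropyl-1,3-dioxolan-2-yl)acetyl]-3,3-dimethyl-2,4-bis(3-methylbut-2-en-1-yl)cyclohexan-1-one, same spatial arrangement at the two stereocentres as 22 | CC(C)=CC[C@@H]1C/C(=C/O)C(=O)[C@](CC=C(C)C)(C(=O)CC2(C(C)C)OCCO2)C1(C)C | intermediate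
28 | (1R,3S,5R)-3-[(2-isopropyl-1,3-dioxolan-2-yl)acetyl]-1,4,4-trimethyl-3,5-bis(3-methylbut-2-en-1-yl)-2-oxocyclohexane-1-carbaldehyde, formyl and acyl groups and the 5-prenyl group all cis | CC(C)=CC[C@@H]1C[C@@](C=O)(C)C(=O)[C@](CC=C(C)C)(C(=O)CC2(C(C)C)OCCO2)C1(C)C | intermediate
29 | (1S,5R,7R)-4-hydroxy-3-(2-isopropyl-1,3-dioxolan-2-yl)-5,8,8-trimethyl-1,7-bis(3-methylbut-2-en-1-yl)bicyclo[3.3.1]nonane-2,9-dione, C3 and C4 epimers, C7 side chain on the face of the C2–C4 bridge | CC(C)=CC[C@@H]1C[C@@]2(C)C(=O)[C@](CC=C(C)C)(C(=O)C(C3(C(C)C)OCCO3)C2O)C1(C)C | intermediate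
30 | (1R,5R,7R)-4-hydroxy-3-(2-isopropyl-1,3-dioxolan-2-yl)-5,8,8-trimethyl-1,7-bis(3-methylbut-2-en-1-yl)bicyclo[3.3.1]non-3-ene-2,9-dione (enol of the 2,4,9-trione) | CC(C)=CC[C@@H]1C[C@@]2(C)C(=O)[C@](CC=C(C)C)(C(=O)C(C3(C(C)C)OCCO3)=C2O)C1(C)C | intermediate
31 | (1R,5R,7R)-4-hydroxy-5,8,8-trimethyl-1,7-bis(3-methylbut-2-en-1-yl)-3-(2-methylpropanoyl)bicyclo[3.3.1]non-3-ene-2,9-dione (CNP0265287.1) | CC(C)=CC[C@@H]1C[C@@]2(C)C(=O)[C@](CC=C(C)C)(C(=O)C(C(=O)C(C)C)=C2O)C1(C)C | target

## Step count and risks

Total step count: 15.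
Longest linear sequence: 10 steps (1, 2, 3, 8, 9, 10, 12, 13, 14, 15; the line 4, 5, 7, 8, 9, 10, 12, 13, 14, 15 has the same length).

The three steps most likely to fail:

Step 10. The one-pot cuprate addition and C-prenylation must build a quaternary carbon next to the new quaternary C8; O-alkylation or no alkylation is the danger. The fallback sets out from 20. Me2CuLi is added and the reaction is quenched with aqueous NH4Cl, giving the enolised 2-acyl-3,3-dimethyl-4-prenylcyclohexanone F1. A Tsuji–Trost allylation (allyl methyl carbonate, Pd(PPh3)4, THF) alkylates this soft β-diketone at carbon under neutral conditions with the same facial bias and gives the C1-allyl diketone F2. Olefin cross-metathesis with 2-methylbut-2-ene (second-generation Grubbs catalyst, 40 °C) then turns allyl into prenyl and comes back to the route at 22.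

Step 12. The base may enolise the side-chain methylene C3 instead of the ring methylene C5. The fallback sets out from 22, which is heated with tert-butoxybis(dimethylamino)methane in toluene at 90 °C. This reversible condensation aminomethylenates the unhindered ring methylene under thermodynamic control and gives the (dimethylamino)methylidene ketone F3. Mild hydrolysis (AcOH/NaOAc, THF–H2O) frees the hydroxymethylene ketone and comes back to the route at 27.

Step 14. The aldol ring closure needs the conformer with acyl and formyl groups both axial; the enolate could instead open the ketal, or the aldolate could revert. The fallback sets out from 28. Pinnick oxidation (NaClO2, NaH2PO4, 2-methylbut-2-ene, t-BuOH–H2O) gives the ring B carboxylic acid F4, and TMSCHN2 (MeOH–toluene) gives the ring B methyl ester F5. A Dieckmann-type Claisen condensation of the C3 enolate onto the ester (KOt-Bu, THF, 0 °C) closes ring A at the trione oxidation level and comes back to the route at 30, which is hydrolysed as in step 15.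

## Further compounds

F1 | step 10 | (4S)-2-[(2-isopropyl-1,3-dioxolan-2-yl)acetyl]-3,3-dimethyl-4-(3-methylbut-2-en-1-yl)cyclohexan-1-one, drawn as its ring enol | CC(C)=CC[C@@H]1CCC(O)=C(C(=O)CC2(C(C)C)OCCO2)C1(C)C
F2 | step 10 | (2R,4S)-2-[(2-isopropyl-1,3-dioxolan-2-yl)acetyl]-3,3-dimethyl-4-(3-methylbut-2-en-1-yl)-2-(prop-2-en-1-yl)cyclohexan-1-one | CC(C)=CC[C@@H]1CCC(=O)[C@](CC=C)(C(=O)CC2(C(C)C)OCCO2)C1(C)C
F3 | step 12 | (6E)-6-[(dimethylamino)methylidene] derivative of 22, other centres as in 22 | CC(C)=CC[C@@H]1C/C(=C\N(C)C)C(=O)[C@](CC=C(C)C)(C(=O)CC2(C(C)C)OCCO2)C1(C)C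
F4 | step 14 | carboxylic acid corresponding to aldehyde 28 (CHO replaced by CO2H, same configuration) | CC(C)=CC[C@@H]1C[C@@](C(=O)O)(C)C(=O)[C@](CC=C(C)C)(C(=O)CC2(C(C)C)OCCO2)C1(C)C
F5 | step 14 | methyl ester of F4 | CC(C)=CC[C@@H]1C[C@@](C(=O)OC)(C)C(=O)[C@](CC=C(C)C)(C(=O)CC2(C(C)C)OCCO2)C1(C)C
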